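**Assumption:** atoms are labelled with germacrane numbering (C1 ketone, C4=C5 olefin, C6 lactone carbinol, C7, C8 ester carbinol, C10 tertiary carbinol, C11–C13 methylene‑lactone carbons, C14/C15 methyls). The target is read as the (6R,7R,8R,10R)‑4Z isomer carrying an (E)‑2‑methylbut‑2‑enoate (tiglate).

## Retrosynthetic overview

1. C8–O ester last: Mitsunobu inversion of the 8α‑alcohol with tiglic acid.
2. Ten‑membered carbocycle: intramolecular Nozaki–Hiyama–Kishi allylation closing C7–C8 from a 3‑(bromomethyl)butenolide onto a C8 aldehyde; this one step sets C7 and C8 and unveils the α‑methylene lactone.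
3. Butenolide (formed first): ester ring‑closing metathesis on the bis‑allylic C6 alcohol.
4. C3–C4 bond: palladium‑catalysed ring‑opening coupling of a cyclopropanol (C1–C3, C8–C10, C14; from (R)‑citramalic acid by Kulinkovich reaction) with a (Z)‑alkenyl iodide (C4–C7, C15; from acrolein and propynylmagnesium bromide).
5. Ring order: five‑membered lactone first, ten‑membered carbocycle second; C10 from the chiral pool, C6 from a Sharpless kinetic resolution.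

## Route

Step 1
Reactants: 1 (R)‑citramalic acid
Product: 2 2‑[(4R)‑2,2,4‑trimethyl‑5‑oxo‑1,3‑dioxolan‑4‑yl]acetic acid
Conditions: 2,2‑dimethoxypropane, TsOH·H2O (cat.), rt
Reagents that add atoms: 2,2‑dimethoxypropane, COC(C)(C)OC
Why: Acid‑catalysed acetalisation (dioxolanone formation) ties the tertiary α‑hydroxy acid into a five‑membered acetonide and leaves only the CH2CO2H carboxyl free, without touching the stereocentre that becomes C10.

Step 2
Reactants: 2 2‑[(4R)‑2,2,4‑trimethyl‑5‑oxo‑1,3‑dioxolan‑4‑yl]acetic acid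
Product: 4 (3R)‑3‑hydroxy‑3‑methyloxolan‑2‑one, via dioxolanone alcohol 3 (not isolated)
Conditions: BH3·SMe2, THF, 0 °C → rt; then TsOH (cat.), CH2Cl2, rt
Reagents that add atoms: none
Why: Chemoselective borane reduction of the free carboxylic acid gives the primary alcohol, which lactonises under acid (intramolecular transesterification with loss of acetone) to the γ‑lactone with C10 unchanged.

Step 3
Reactants: 4 (3R)‑3‑hydroxy‑3‑methyloxolan‑2‑one
Product: 5 (3R)‑3‑(1‑hydroxycyclopropyl)butane‑1,3‑diol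
Conditions: EtMgBr (4.5 equiv), Ti(OiPr)4 (0.3 equiv), THF, 0 °C → rt; aq. NH4Cl
Reagents that add atoms: ethylmagnesium bromide, CC[Mg]Br
Why: Kulinkovich reaction: the titanacyclopropane generated from EtMgBr and Ti(OiPr)4 converts the lactone carbonyl (C1) into a cyclopropanol whose two CH2 groups are C2 and C3, the quaternary stereocentre not taking part.

Step 4
Reactants: 5 (3R)‑3‑(1‑hydroxycyclopropyl)butane‑1,3‑diol
Product: 6 1‑[(2R)‑4‑[(tert‑butyldimethylsilyl)oxy]‑2‑hydroxybutan‑2‑yl]cyclopropan‑1‑ol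
Conditions: TBSCl (1.05 equiv), imidazole, CH2Cl2, 0 °C
Reagents that add atoms: tert‑butyldimethylsilyl chloride, CC(C)(C)[Si](C)(C)Cl
Why: Sterically controlled silylation protects only the primary C8 hydroxyl, the two tertiary hydroxyls being unreactive under these conditions.

Step 5
Reactants: 7 prop‑2‑enal (acrolein); 8 prop‑1‑yn‑1‑ylmagnesium bromide
Product: 9 rac‑hex‑1‑en‑4‑yn‑3‑ol
Conditions: THF, −78 → 0 °C; aq. NH4Cl
Reagents that add atoms: none
Why: Grignard 1,2‑addition of the alkynyl nucleophile to the enal carbonyl assembles C4–C7 and C15 as a racemic vinyl propynyl carbinol.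

Step 6
Reactants: 9 rac‑hex‑1‑en‑4‑yn‑3‑ol
Product: 10 (3S)‑hex‑1‑en‑4‑yn‑3‑ol
Conditions: Ti(OiPr)4 (0.15 equiv), L‑(+)‑diisopropyl tartrate (0.18 equiv), tBuOOH (0.6 equiv), 4 Å MS, CH2Cl2, −20 °C, ca. 55% conversion
Reagents that add atoms: none
Why: Sharpless kinetic resolution: with the L‑(+)‑tartrate catalyst the (R)‑alcohol is epoxidised fast at its vinyl group (erythro epoxy alcohol), so the unreacted (S)‑enantiomer, which carries the future C6 configuration, is recovered in high ee.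

Step 7
Reactants: 10 (3S)‑hex‑1‑en‑4‑yn‑3‑ol
Product: 12 (3S,4Z)‑5‑iodohexa‑1,4‑dien‑3‑ol, via cyclic alkenylalanate 11 (not isolated)
Conditions: NaAlH2(OCH2CH2OMe)2, THF, 0 °C → rt; then I2, −78 → 0 °C
Reagents that add atoms: iodine, II; sodium bis(2‑methoxyethoxy)aluminium dihydride, [Na+].[AlH2-](OCCOC)OCCOC (its atoms stay only in 11)
Why: Hydroxyl‑directed trans‑hydroalumination of the propargylic alcohol puts aluminium on the distal alkyne carbon cis to the carbinol, and iodinolysis with retention gives the (Z)‑alkenyl iodide that fixes the C4=C5 geometry.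

Step 8
Reactants: 6 1‑[(2R)‑4‑[(tert‑butyldimethylsilyl)oxy]‑2‑hydroxybutan‑2‑yl]cyclopropan‑1‑ol; 12 (3S,4Z)‑5‑iodohexa‑1,4‑dien‑3‑ol
Product: 13 (3R,7Z,9S)‑1‑[(tert‑butyldimethylsilyl)oxy]‑3,9‑dihydroxy‑3,7‑dimethylundeca‑7,10‑dien‑4‑one
Conditions: Pd(OAc)2 (10 mol %), XPhos (20 mol %), Cs2CO3 (2 equiv), toluene, 60 °C
Reagents that add atoms: none
Why: Palladium‑catalysed ring‑opening cross‑coupling of a cyclopropanol: β‑carbon elimination of the palladium cyclopropoxide gives a palladium homoenolate, and reductive elimination with the alkenyl group forms C3–C4 with retention of the Z geometry and unveils the C1 ketone.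

Step 9
Reactants: 13 (3R,7Z,9S)‑1‑[(tert‑butyldimethylsilyl)oxy]‑3,9‑dihydroxy‑3,7‑dimethylundeca‑7,10‑dien‑4‑one; 14 2‑(bromomethyl)prop‑2‑enoic acid
Product: 15 (3S,4Z,9R)‑11‑[(tert‑butyldimethylsilyl)oxy]‑9‑hydroxy‑5,9‑dimethyl‑8‑oxoundeca‑1,4‑dien‑3‑yl 2‑(bromomethyl)prop‑2‑enoate
Conditions: DCC, DMAP (cat.), CH2Cl2, −10 °C → rt
Reagents that add atoms: none
Why: Steglich esterification acylates the only secondary hydroxyl (C6) with retention, the tertiary C10 hydroxyl being inert.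

Step 10
Reactants: 15 (3S,4Z,9R)‑11‑[(tert‑butyldimethylsilyl)oxy]‑9‑hydroxy‑5,9‑dimethyl‑8‑oxoundeca‑1,4‑dien‑3‑yl 2‑(bromomethyl)prop‑2‑enoate
Product: 16 (5R)‑3‑(bromomethyl)‑5‑[(1Z,6R)‑8‑[(tert‑butyldimethylsilyl)oxy]‑6‑hydroxy‑2,6‑dimethyl‑5‑oxooct‑1‑en‑1‑yl]furan‑2(5H)‑one
Conditions: second‑generation Grubbs catalyst RuCl2(=CHPh)(H2IMes)(PCy3) (5 mol %), CH2Cl2 (5 mM), 40 °C
Reagents that add atoms: none
Why: Ring‑closing metathesis between the terminal vinyl group and the acrylate closes the five‑membered butenolide (C7=C11) under neutral conditions and leaves the hindered trisubstituted Z olefin untouched.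

Step 11
Reactants: 16 (5R)‑3‑(bromomethyl)‑5‑[(1Z,6R)‑8‑[(tert‑butyldimethylsilyl)oxy]‑6‑hydroxy‑2,6‑dimethyl‑5‑oxooct‑1‑en‑1‑yl]furan‑2(5H)‑one
Product: 17 (5R)‑3‑(bromomethyl)‑5‑[(1Z,6R)‑6,8‑dihydroxy‑2,6‑dimethyl‑5‑oxooct‑1‑en‑1‑yl]furan‑2(5H)‑one
Conditions: 48% aq. HF, MeCN, 0 °C
Reagents that add atoms: none
Why: Acidic fluoride desilylation frees the primary C8 hydroxyl without any base, so the allylic bromide and the epimerisable butenolide C6–H survive.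

Step 12
Reactants: 17 (5R)‑3‑(bromomethyl)‑5‑[(1Z,6R)‑6,8‑dihydroxy‑2,6‑dimethyl‑5‑oxooct‑1‑en‑1‑yl]furan‑2(5H)‑one
Product: 18 (3R,7Z)‑8‑[(2R)‑4‑(bromomethyl)‑5‑oxo‑2,5‑dihydrofuran‑2‑yl]‑3‑hydroxy‑3,7‑dimethyl‑4‑oxooct‑7‑enal
Conditions: Dess–Martin periodinane, CH2Cl2, 0 °C → rt; used at once
Reagents that add atoms: none
Why: Dess–Martin oxidation converts the primary alcohol into the C8 aldehyde under near‑neutral conditions, the tertiary alcohol being unable to oxidise.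

Step 13
Reactants: 18 (3R,7Z)‑8‑[(2R)‑4‑(bromomethyl)‑5‑oxo‑2,5‑dihydrofuran‑2‑yl]‑3‑hydroxy‑3,7‑dimethyl‑4‑oxooct‑7‑enal
Product: 19 (6R,7R,8S,10R)‑8,10‑dihydroxy‑1‑oxogermacra‑4Z,11(13)‑dien‑12,6‑olide (8α‑alcohol)
Conditions: CrCl2 (10 equiv), THF (2 mM, slow addition), rt; aq. NH4Cl
Reagents that add atoms: none
Why: Intramolecular Nozaki–Hiyama–Kishi (Barbier‑type) allylation: the allylchromium formed from the bromide adds through its γ‑carbon (C7) to the aldehyde in preference to the hindered ketone, on the butenolide face anti to the C6 alkenyl substituent (trans lactone, 7R) and through a chair Zimmerman–Traxler transition state of the ring‑locked E‑type allylmetal with the aldehyde chain equatorial (anti adduct, 8S), closing the ten‑membered ring and creating the exocyclic methylene.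

Step 14
Reactants: 19 (6R,7R,8S,10R)‑8,10‑dihydroxy‑1‑oxogermacra‑4Z,11(13)‑dien‑12,6‑olide; 20 (E)‑2‑methylbut‑2‑enoic acid (tiglic acid)
Product: 21 (6R,7R,8R,10R)‑10‑hydroxy‑1‑oxo‑8‑[(E)‑2‑methylbut‑2‑enoyloxy]germacra‑4Z,11(13)‑dien‑12,6‑olide (target CNP0345906.3)
Conditions: PPh3, DIAD, toluene, 0 °C → rt (betaine pre‑formed before 19 is added)
Reagents that add atoms: none
Why: Mitsunobu esterification: SN2 displacement of the C8 oxyphosphonium by tiglate inverts C8 from S to R while installing the ester, the tertiary C10 hydroxyl not reacting.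

## Compound list

1 | (R)‑citramalic acid, (2R)‑2‑hydroxy‑2‑methylbutanedioic acid | OC(=O)[C@](C)(O)CC(=O)O | starting material
2 | 2‑[(4R)‑2,2,4‑trimethyl‑5‑oxo‑1,3‑dioxolan‑4‑yl]acetic acid | OC(=O)C[C@@]1(C)OC(C)(C)OC1=O | intermediate
3 | (5R)‑5‑(2‑hydroxyethyl)‑2,2,5‑trimethyl‑1,3‑dioxolan‑4‑one | OCC[C@@]1(C)OC(C)(C)OC1=O | intermediate
4 | (3R)‑3‑hydroxy‑3‑methyloxolan‑2‑one | O=C1OCC[C@@]1(C)O | intermediate
5 | (3R)‑3‑(1‑hydroxycyclopropyl)butane‑1,3‑diol | OCC[C@@](C)(O)C1(O)CC1 | intermediate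
6 | 1‑[(2R)‑4‑[(tert‑butyldimethylsilyl)oxy]‑2‑hydroxybutan‑2‑yl]cyclopropan‑1‑ol | CC(C)(C)[Si](C)(C)OCC[C@@](C)(O)C1(O)CC1 | intermediate
7 | prop‑2‑enal (acrolein) | C=CC=O | starting material
8 | prop‑1‑yn‑1‑ylmagnesium bromide | CC#C[Mg]Br | starting material
9 | rac‑hex‑1‑en‑4‑yn‑3‑ol | C=CC(O)C#CC | intermediate
10 | (3S)‑hex‑1‑en‑4‑yn‑3‑ol | C=C[C@H](O)C#CC | intermediate
11 | sodium (5S)‑5‑ethenyl‑2,2‑bis(2‑methoxyethoxy)‑3‑methyl‑2,5‑dihydro‑1,2‑oxaluminol‑2‑uide (cyclic alkenylalanate) | C=C[C@H]1C=C(C)[Al-](OCCOC)(OCCOC)O1.[Na+] | intermediate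
12 | (3S,4Z)‑5‑iodohexa‑1,4‑dien‑3‑ol | C=C[C@H](O)/C=C(/C)I | intermediate
13 | (3R,7Z,9S)‑1‑[(tert‑butyldimethylsilyl)oxy]‑3,9‑dihydroxy‑3,7‑dimethylundeca‑7,10‑dien‑4‑one | C=C[C@H](O)/C=C(/C)CCC(=O)[C@](C)(O)CCO[Si](C)(C)C(C)(C)C | intermediate
14 | 2‑(bromomethyl)prop‑2‑enoic acid | C=C(CBr)C(=O)O | starting material
15 | (3S,4Z,9R)‑11‑[(tert‑butyldimethylsilyl)oxy]‑9‑hydroxy‑5,9‑dimethyl‑8‑oxoundeca‑1,4‑dien‑3‑yl 2‑(bromomethyl)prop‑2‑enoate | C=C[C@H](OC(=O)C(=C)CBr)/C=C(/C)CCC(=O)[C@](C)(O)CCO[Si](C)(C)C(C)(C)C | intermediate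
16 | (5R)‑3‑(bromomethyl)‑5‑[(1Z,6R)‑8‑[(tert‑butyldimethylsilyl)oxy]‑6‑hydroxy‑2,6‑dimethyl‑5‑oxooct‑1‑en‑1‑yl]furan‑2(5H)‑one | BrCC1=C[C@@H](/C=C(/C)CCC(=O)[C@](C)(O)CCO[Si](C)(C)C(C)(C)C)OC1=O | intermediate
17 | (5R)‑3‑(bromomethyl)‑5‑[(1Z,6R)‑6,8‑dihydroxy‑2,6‑dimethyl‑5‑oxooct‑1‑en‑1‑yl]furan‑2(5H)‑one | BrCC1=C[C@@H](/C=C(/C)CCC(=O)[C@](C)(O)CCO)OC1=O | intermediate
18 | (3R,7Z)‑8‑[(2R)‑4‑(bromomethyl)‑5‑oxo‑2,5‑dihydrofuran‑2‑yl]‑3‑hydroxy‑3,7‑dimethyl‑4‑oxooct‑7‑enal | BrCC1=C[C@@H](/C=C(/C)CCC(=O)[C@](C)(O)CC=O)OC1=O | intermediate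
19 | (6R,7R,8S,10R)‑8,10‑dihydroxy‑1‑oxogermacra‑4Z,11(13)‑dien‑12,6‑olide (8α‑alcohol) | C=C1C(=O)O[C@@H]2/C=C(/C)CCC(=O)[C@](C)(O)C[C@H](O)[C@@H]12 | intermediate
20 | (E)‑2‑methylbut‑2‑enoic acid (tiglic acid) | C/C=C(\C)C(=O)O | starting material
21 | (6R,7R,8R,10R)‑10‑hydroxy‑1‑oxo‑8‑[(E)‑2‑methylbut‑2‑enoyloxy]germacra‑4Z,11(13)‑dien‑12,6‑olide | C=C1C(=O)O[C@@H]2/C=C(/C)CCC(=O)[C@](C)(O)C[C@@H](OC(=O)/C(C)=C/C)[C@@H]12 | target

## Step count and risk

Total step count: 14. Longest linear sequence: 11 steps (steps 1–4 and 8–14, from 1).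

**Step 8 (cyclopropanol/alkenyl iodide coupling).** Risks are β‑hydride elimination of the palladium homoenolate to an enone and palladium‑mediated oxidation of the free allylic alcohol. The fallback sets out from 6 and 12 and comes back at 13. Cyclopropanol 6 is opened with N‑iodosuccinimide (CH2Cl2, 0 °C) to the β‑iodo ketone (3R)‑1‑[(tert‑butyldimethylsilyl)oxy]‑3‑hydroxy‑6‑iodo‑3‑methylhexan‑4‑one F1. Zinc dust and LiCl in THF convert it into the alkylzinc iodide [(4R)‑6‑[(tert‑butyldimethylsilyl)oxy]‑4‑hydroxy‑4‑methyl‑3‑oxohexyl]zinc iodide F2. Negishi coupling of F2 (slow addition) with 12 under Pd(PPh3)4 in THF at rt then gives 13. This replaces the alkoxide‑triggered ring opening by a preformed organozinc nucleophile.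

**Step 13 (chromium‑mediated macrocyclisation).** Risks are ring strain and dimerisation, competing attack of C7 on the C1 ketone (a seven‑membered ring), and the C8 configuration, which rests on a transition‑state model. The fallback sets out from 17 and comes back at 21. Bromide 17 is converted with Bu3SnSnBu3 and Pd(PPh3)4 into the allylstannane (5R)‑5‑[(1Z,6R)‑6,8‑dihydroxy‑2,6‑dimethyl‑5‑oxooct‑1‑en‑1‑yl]‑3‑[(tributylstannyl)methyl]furan‑2(5H)‑one F3. Dess–Martin oxidation gives the stannyl aldehyde (3R,7Z)‑3‑hydroxy‑3,7‑dimethyl‑4‑oxo‑8‑[(2R)‑5‑oxo‑4‑[(tributylstannyl)methyl]‑2,5‑dihydrofuran‑2‑yl]oct‑7‑enal F4. BF3·OEt2 (CH2Cl2, −78 °C, high dilution) closes the ring through an open antiperiplanar SE2′ transition state, which favours the syn adduct, the 8β‑alcohol (6R,7R,8R,10R)‑8,10‑dihydroxy‑1‑oxogermacra‑4Z,11(13)‑dien‑12,6‑olide F5. F5 is esterified with retention by 20 (2,4,6‑trichlorobenzoyl chloride, Et3N, DMAP) to give 21, so no inversion step is needed. The same retentive esterification applies if the chromium closure itself delivers F5 and not 19.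

**Step 14 (Mitsunobu inversion).** Risks are the hindered ring alcohol (elimination) and reversible phosphine addition to the α‑methylene lactone. The fallback sets out from 19 and comes back at 21. 19 is converted with ClCH2SO2Cl and pyridine (CH2Cl2, 0 °C) into the chloromethanesulfonate (6R,7S,8S,10R)‑8‑[(chloromethanesulfonyl)oxy]‑10‑hydroxy‑1‑oxogermacra‑4Z,11(13)‑dien‑12,6‑olide F6. F6 is displaced with inversion by cesium (E)‑2‑methylbut‑2‑enoate (from 20 and Cs2CO3) with 18‑crown‑6 in toluene at 60 °C to give 21.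

## Further compounds

F1 | step 8 | (3R)‑1‑[(tert‑butyldimethylsilyl)oxy]‑3‑hydroxy‑6‑iodo‑3‑methylhexan‑4‑one | ICCC(=O)[C@](C)(O)CCO[Si](C)(C)C(C)(C)C
F2 | step 8 | [(4R)‑6‑[(tert‑butyldimethylsilyl)oxy]‑4‑hydroxy‑4‑methyl‑3‑oxohexyl]zinc iodide | I[Zn]CCC(=O)[C@](C)(O)CCO[Si](C)(C)C(C)(C)C
F3 | step 13 | (5R)‑5‑[(1Z,6R)‑6,8‑dihydroxy‑2,6‑dimethyl‑5‑oxooct‑1‑en‑1‑yl]‑3‑[(tributylstannyl)methyl]furan‑2(5H)‑one | CCCC[Sn](CCCC)(CCCC)CC1=C[C@@H](/C=C(/C)CCC(=O)[C@](C)(O)CCO)OC1=O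
F4 | step 13 | (3R,7Z)‑3‑hydroxy‑3,7‑dimethyl‑4‑oxo‑8‑[(2R)‑5‑oxo‑4‑[(tributylstannyl)methyl]‑2,5‑dihydrofuran‑2‑yl]oct‑7‑enal | CCCC[Sn](CCCC)(CCCC)CC1=C[C@@H](/C=C(/C)CCC(=O)[C@](C)(O)CC=O)OC1=O
F5 | step 13 | (6R,7R,8R,10R)‑8,10‑dihydroxy‑1‑oxogermacra‑4Z,11(13)‑dien‑12,6‑olide (8β‑alcohol) | C=C1C(=O)O[C@@H]2/C=C(/C)CCC(=O)[C@](C)(O)C[C@@H](O)[C@@H]12
F6 | step 14 | (6R,7S,8S,10R)‑8‑[(chloromethanesulfonyl)oxy]‑10‑hydroxy‑1‑oxogermacra‑4Z,11(13)‑dien‑12,6‑olide | C=C1C(=O)O[C@@H]2/C=C(/C)CCC(=O)[C@](C)(O)C[C@H](OS(=O)(=O)CCl)[C@@H]12
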